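## Structural features

The target is a flavone. Benzo ring A (C4a, C5, C6, C7, C8, C8a) is fused through the C4a–C8a bond to the 4-pyranone ring C (O1, C2, C3, C4), and ring C carries the resorcinol ring B through the C2–C1' bond. Ring A has the phloroglucinol pattern, with hydroxyls on C5 and C7 and the ring oxygen O1 on C8a. Between those two hydroxyls, C6 bears the 3-hydroxy-3-methylbutyl chain, and ring B has hydroxyls on C2' and C4'. There is no stereocentre, so the only stereochemical element of the route is the geometry of the acyclic enol-ether double bond that later becomes C2=C3 of ring C. The fragile group is the tertiary alcohol, held two carbons away from a ring flanked by the C5 and C7 hydroxyls: acid would ionise it and lead to dehydration or to a 2,2-dimethylchroman, so the end of the route must be neutral. The real difficulty is regiochemical, because C6 and C8 are activated by the same three oxygens and the chain must go to C6 alone while a second electron-rich ring is present. The key step uses the position of C4a between C8a (bearing O1) and C5 (bearing oxygen): before ring C exists, C4a is one of two equivalent ortho carbons of a mirror-symmetric 3,5-dioxygenated phenoxy ring, so acylation by the C4 carboxyl carbon forms C4–C4a and closes ring C without a regiochemical choice.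

## Logic of the disconnections

14 to 13. The three O–benzyl bonds are cut and the two saturated side-chain carbons next to C6 are taken back to a triple bond. This lets the last operation be a single neutral hydrogenation, which the tertiary alcohol next to two phenols tolerates. The forward step must remove three benzyl groups and saturate the alkyne without reducing C2=C3 of ring C or cleaving the tertiary C–O bond.

13 to 11 and 12. The bond between C6 and the first side-chain carbon is cut. This splits off all five side-chain carbons as the purchasable alkynol 12 and leaves an aryl iodide. The forward sp2–sp coupling must occur at a hindered, electron-rich iodide with a free ortho hydroxyl, without that hydroxyl adding to the new alkyne.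

11 to 10. The C6–I bond is cut. The halogen is the only handle needed to mark C6, and the free C5 hydroxyl of 10 is what directs it there. The forward iodination must choose C6 over C8 and over ring B.

10 to 9. The O5–benzyl bond is re-formed in the backward sense, so that both oxygens of ring A carry the same group. This restores the symmetry that the ring closure needs. The forward step must remove one benzyl group out of four, which the chelation of O5 to the C4 carbonyl should allow.

9 to 7 (through 8). The C4–C4a bond is cut, opening ring C to an acyclic (Z)-3-aryloxy-3-arylacrylic acid. Both aromatic rings then come from separate, simple pieces joined only by an enol-ether oxygen. The forward acylation needs the carboxyl cis to the aryloxy group and activation mild enough for four benzyl ethers and an enol ether.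

7 to 6. The acid is traced to its methyl ester. The ester is what makes the alkyne of the next precursor a conjugate acceptor. The forward hydrolysis must leave the enol-ether geometry and the C2–O1 bond intact.

6 to 4 and 5. The C2–O1 bond is cut, giving an aryl ynoate and a symmetric phenol. This is the convergent point of the route. The forward oxa-conjugate addition must occur through oxygen, not carbon, of the phenoxide and in anti fashion, so that the (Z) isomer results.

4 to 2 (through 3) and 2 to 1. The C3–C4 bond and then the C2–C3 multiple bond are cut, back to an aromatic aldehyde, a one-carbon dibromomethylene unit and a chloroformate carbon. All of ring C's carbons thus come from cheap one-carbon reagents. The forward steps need an organolithium at low temperature in the presence of two benzyl ethers.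

## Other disconnections considered

Alternative 1: Ring A is cut at C4a–C5. The precursor is the pyranone-tethered β-keto ester A2, in which a 2-aryl-4-pyranone carries at its other α-carbon (future C8a) a chain with the future C8 methylene, C7 ketone, C6 methine with the protected side chain, and C5 methyl ester. Base would form an extended dienolate through the C8 methylene; the pyranone carbon that becomes C4a would attack the ester, and enolisation would aromatise ring A to give A1.
- In its favour: the side chain is placed on C6 by simple alkylation of a β-keto ester before ring A exists, so there is no C6/C8 question, no halogenation and no palladium coupling. On regiocontrol at C6 this plan is better than the chosen one. It is also the equal of the chosen plan in giving a symmetric-free, unambiguous ring closure.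
- Against it: the most acidic proton of A2 is the one between ketone and ester, not the C8 methylene, so a polyanion would be needed. 4-Pyranones are prone to conjugate addition and ring opening by strong bases. O-acylation or aldol closure onto the pyranone carbonyl could compete.
- Comparison: mechanistically, a Claisen condensation at a pyranone α-carbon is less secure than a Friedel–Crafts acylation of a phloroglucinol ether. A2 needs a multistep assembly from a 2-aryl-6-methylpyranone, and A1 still needs two deprotections, so the step count should be equal at best and probably higher.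

Alternative 2: Ring B is cut at C1'–C2' and C5'–C6'. The ethynylchromone A4 would act as dienophile toward the 1,3-bis(silyloxy)diene A5; cycloaddition, loss of trimethylsilanol and desilylation would give A3.
- In its favour: the polarity of the two partners fixes the orientation, with the nucleophilic diene terminus bonding to the terminal alkyne carbon. The reaction is thermal and free of acid, so toward benzyl ethers it is the equal of, or gentler than, the chosen acylation. It also delivers O2' and O4' differentiated.
- Against it: it builds the one ring that can be bought complete as a resorcinol aldehyde and leaves the real problem, the chain on C6, untouched. All of the steps after the key step of the chosen plan would still be needed. The free 4'-hydroxyl of A3 would have to be protected first, since a free phenol in ring B would draw the iodinating agent there. A4 needs several steps from a 2-hydroxyacetophenone, A5 is moisture-sensitive, and the diene could add to C2 of the chromone in Michael fashion.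
- Comparison: structurally it solves nothing that the chosen plan leaves open, and in step economy it is clearly worse.

Alternative 3: Ring A is cut at C8–C8a, C5–C6, C7–C8 and C4a–C5. Irradiation of the pyranonyl diazo ketone A7 with the siloxyalkyne A8 would trigger Wolff rearrangement to a pyranonylketene, (2+2) cycloaddition, four-electron ring opening and six-electron electrocyclisation onto the pyranone carbon that becomes C4a, giving A6 on heating.
- In its favour: four bonds and the whole of ring A, with the chain on C6 and O5 and O7 differentiated, would form in one operation with complete regiocontrol. On bond economy of the key step and on regiocontrol this plan is better than the chosen one.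
- Against it: A7 requires diazomethane-type or diazo-transfer chemistry on a pyranone carboxylic acid, which is a handling hazard. A8 needs its own multistep synthesis and is hydrolytically sensitive. The 2-aryl-4-pyranone chromophore absorbs strongly and has photochemistry of its own. The electrocyclisation must engage a cross-conjugated pyranone double bond. Two kinds of silyl ether plus the benzyl ethers mean two deprotection operations at the end where the chosen plan has one.
- Comparison: because both partners are elaborate, the overall step count should exceed that of the chosen plan, which joins three purchasable fragments by classical reactions.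

Key step: step 5

Assumption: 2,4-bis(benzyloxy)benzaldehyde (1) and 3,5-bis(benzyloxy)phenol (5) are treated as purchasable building blocks, so no benzylation step is included.

## Route

Step 1
Reactants: 1 2,4-bis(benzyloxy)benzaldehyde
Product: 2 2,4-bis(benzyloxy)-1-(2,2-dibromovinyl)benzene
Conditions: CBr4 (2 equiv), PPh3 (4 equiv), CH2Cl2, 0 °C
Reagents that add atoms: carbon tetrabromide, BrC(Br)(Br)Br
Why: First stage of the Corey–Fuchs homologation: the dibromomethylene ylide formed from CBr4 and PPh3 undergoes a Wittig reaction with the aldehyde; benzyl ethers are inert to these conditions.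

Step 2
Reactants: 2 2,4-bis(benzyloxy)-1-(2,2-dibromovinyl)benzene
Product: 4 methyl 3-[2,4-bis(benzyloxy)phenyl]prop-2-ynoate, via lithium arylacetylide 3 (not isolated)
Conditions: n-BuLi (2.2 equiv), THF, −78 °C; then ClCO2Me, −78 to 0 °C
Reagents that add atoms: methyl chloroformate, COC(=O)Cl
Why: Second stage of the Corey–Fuchs sequence: bromine–lithium exchange and Fritsch–Buttenberg–Wiechell rearrangement give the alkyne, which the second equivalent of base converts into acetylide 3; C-acylation by the chloroformate gives the ynoate, and at −78 °C the exchange should be much faster than metalation of the benzyl ethers.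

Step 3
Reactants: 4 methyl 3-[2,4-bis(benzyloxy)phenyl]prop-2-ynoate; 5 3,5-bis(benzyloxy)phenol
Product: 6 methyl (Z)-3-[3,5-bis(benzyloxy)phenoxy]-3-[2,4-bis(benzyloxy)phenyl]prop-2-enoate
Conditions: Cs2CO3 (0.2 equiv), DMSO, 60 °C
Reagents that add atoms: none
Why: Oxa-Michael addition of the caesium phenoxide of 5 to the β-carbon of ynoate 4; the resulting vinyl anion is protonated by more phenol on the side away from the incoming oxygen, so the net anti addition places the aryloxy group cis to the ester, which is the (Z) isomer, and the base is regenerated.

Step 4
Reactants: 6 methyl (Z)-3-[3,5-bis(benzyloxy)phenoxy]-3-[2,4-bis(benzyloxy)phenyl]prop-2-enoate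
Product: 7 (Z)-3-[3,5-bis(benzyloxy)phenoxy]-3-[2,4-bis(benzyloxy)phenyl]prop-2-enoic acid
Conditions: LiOH·H2O (3 equiv), THF–MeOH–H2O, 40 °C; then cold 0.5 M HCl to pH 4
Reagents that add atoms: lithium hydroxide, [Li+].[OH-]
Why: Ester saponification by acyl–oxygen cleavage; the electron-rich aryl group on the β-carbon makes conjugate attack of hydroxide slow, and the cold, weakly acidic work-up spares the enol ether and its geometry.

Step 5
Reactants: 7 (Z)-3-[3,5-bis(benzyloxy)phenoxy]-3-[2,4-bis(benzyloxy)phenyl]prop-2-enoic acid
Product: 9 5,7,2',4'-tetrakis(benzyloxy)flavone, via mixed trifluoroacetic anhydride 8 (not isolated)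
Conditions: (CF3CO)2O (2 equiv), CH2Cl2, 0 °C to rt
Reagents that add atoms: none
Why: Trifluoroacetic anhydride turns the carboxyl group of 7 into the mixed anhydride 8, whose acyl carbon, activated by the trifluoroacetic acid released (in the limit an acylium ion stabilised by the β-aryloxy group), is attacked by an ortho carbon of the 3,5-bis(benzyloxy)phenoxy ring; loss of a proton from the arenium ion restores the arene and gives ring C with the new C4–C4a bond. The closest known reaction type is the intramolecular Friedel–Crafts acylation by which 3-aryloxyacrylic and 3-aryloxycinnamic acids are closed to chromones and flavones. Ring C closes in a six-membered mode that is exo with respect to the acyl C=O (6-exo-trig), with an arene carbon as nucleophile. No stereocentre is formed. Site selectivity is secured by the mirror symmetry of the phenoxy ring: its two ortho carbons are equivalent, each ortho to the enol-ether oxygen and ortho and para to a benzyloxy group, and the para carbon cannot reach the acyl group. Geometric selectivity is secured by the (Z) configuration set in step 3, which holds the carboxyl cis to the aryloxy group; a carboxyl cis to ring B would only face C6', which is meta to both ether oxygens and unactivated. Chemoselectivity rests on the absence of a metal halide Lewis acid and of water, so the four benzyl ethers and the enol ether should survive.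

Step 6
Reactants: 9 5,7,2',4'-tetrakis(benzyloxy)flavone
Product: 10 7,2',4'-tris(benzyloxy)-5-hydroxyflavone
Conditions: BCl3 (1.1 equiv), CH2Cl2, −78 °C; then H2O
Reagents that add atoms: none
Why: Chelation-controlled ether cleavage: BCl3 binds between the C4 carbonyl oxygen and O5 in a six-membered chelate, so only the peri benzyl ether is activated for attack of chloride at its benzylic carbon; with about one equivalent at −78 °C the other three benzyl ethers should persist.

Step 7
Reactants: 10 7,2',4'-tris(benzyloxy)-5-hydroxyflavone
Product: 11 7,2',4'-tris(benzyloxy)-5-hydroxy-6-iodoflavone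
Conditions: BnMe3N·ICl2 (1.05 equiv), CaCO3, CH2Cl2–MeOH, rt
Reagents that add atoms: benzyltrimethylammonium dichloroiodate, C[N+](C)(C)Cc1ccccc1.Cl[I-]Cl
Why: Electrophilic aromatic iodination directed ortho to the free C5 hydroxyl, the known regioselective 6-iodination of 5-hydroxy-7-alkoxyflavones; ring A with three oxygen donors should react before ring B with two, and CaCO3 takes up the HCl so the benzyl ethers are not exposed to acid.

Step 8
Reactants: 11 7,2',4'-tris(benzyloxy)-5-hydroxy-6-iodoflavone; 12 2-methylbut-3-yn-2-ol
Product: 13 7,2',4'-tris(benzyloxy)-5-hydroxy-6-(3-hydroxy-3-methylbut-1-yn-1-yl)flavone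
Conditions: PdCl2(PPh3)2 (5 mol%), CuI (10 mol%), Et3N, DMF, 40 °C
Reagents that add atoms: none
Why: Sonogashira coupling: zerovalent palladium inserts into the C6–I bond, the copper acetylide of 12 transmetalates and reductive elimination forms the C6–C(sp) bond; the mild temperature and the hydrogen bond of the C5 hydroxyl to the C4 carbonyl should keep that hydroxyl from adding to the alkyne.

Step 9
Reactants: 13 7,2',4'-tris(benzyloxy)-5-hydroxy-6-(3-hydroxy-3-methylbut-1-yn-1-yl)flavone
Product: 14 5,7,2',4'-tetrahydroxy-6-(3-hydroxy-3-methylbutyl)flavone (CNP0205133.0)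
Conditions: H2 (1 atm), 10% Pd/C, EtOAc–MeOH, rt
Reagents that add atoms: none
Why: Heterogeneous catalytic hydrogenation saturates the alkyne and hydrogenolyses the three benzylic C–O bonds in one neutral operation; the C2=C3 bond of ring C, a vinylogous ester, is reduced much more slowly, and the acid-free medium protects the tertiary alcohol.

## Compound list

1 | 2,4-bis(benzyloxy)benzaldehyde | O=Cc1ccc(OCc2ccccc2)cc1OCc1ccccc1 | starting material
2 | 2,4-bis(benzyloxy)-1-(2,2-dibromovinyl)benzene | BrC(Br)=Cc1ccc(OCc2ccccc2)cc1OCc1ccccc1 | intermediate
3 | lithium [2,4-bis(benzyloxy)phenyl]acetylide (not isolated) | [Li]C#Cc1ccc(OCc2ccccc2)cc1OCc1ccccc1 | intermediate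
4 | methyl 3-[2,4-bis(benzyloxy)phenyl]prop-2-ynoate | COC(=O)C#Cc1ccc(OCc2ccccc2)cc1OCc1ccccc1 | intermediate
5 | 3,5-bis(benzyloxy)phenol | Oc1cc(OCc2ccccc2)cc(OCc2ccccc2)c1 | starting material
6 | methyl (Z)-3-[3,5-bis(benzyloxy)phenoxy]-3-[2,4-bis(benzyloxy)phenyl]prop-2-enoate | COC(=O)/C=C(\Oc1cc(OCc2ccccc2)cc(OCc2ccccc2)c1)c1ccc(OCc2ccccc2)cc1OCc1ccccc1 | intermediate
7 | (Z)-3-[3,5-bis(benzyloxy)phenoxy]-3-[2,4-bis(benzyloxy)phenyl]prop-2-enoic acid | OC(=O)/C=C(\Oc1cc(OCc2ccccc2)cc(OCc2ccccc2)c1)c1ccc(OCc2ccccc2)cc1OCc1ccccc1 | intermediate
8 | (Z)-3-[3,5-bis(benzyloxy)phenoxy]-3-[2,4-bis(benzyloxy)phenyl]prop-2-enoic trifluoroacetic anhydride (not isolated) | O=C(OC(=O)C(F)(F)F)/C=C(\Oc1cc(OCc2ccccc2)cc(OCc2ccccc2)c1)c1ccc(OCc2ccccc2)cc1OCc1ccccc1 | intermediate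
9 | 5,7,2',4'-tetrakis(benzyloxy)flavone | O=c1cc(-c2ccc(OCc3ccccc3)cc2OCc2ccccc2)oc2cc(OCc3ccccc3)cc(OCc3ccccc3)c12 | intermediate
10 | 7,2',4'-tris(benzyloxy)-5-hydroxyflavone | O=c1cc(-c2ccc(OCc3ccccc3)cc2OCc2ccccc2)oc2cc(OCc3ccccc3)cc(O)c12 | intermediate
11 | 7,2',4'-tris(benzyloxy)-5-hydroxy-6-iodoflavone | O=c1cc(-c2ccc(OCc3ccccc3)cc2OCc2ccccc2)oc2cc(OCc3ccccc3)c(I)c(O)c12 | intermediate
12 | 2-methylbut-3-yn-2-ol | CC(C)(O)C#C | starting material
13 | 7,2',4'-tris(benzyloxy)-5-hydroxy-6-(3-hydroxy-3-methylbut-1-yn-1-yl)flavone | CC(C)(O)C#Cc1c(OCc2ccccc2)cc2oc(-c3ccc(OCc4ccccc4)cc3OCc3ccccc3)cc(=O)c2c1O | intermediate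
14 | 5,7,2',4'-tetrahydroxy-6-(3-hydroxy-3-methylbutyl)flavone | CC(C)(O)CCc1c(O)cc2oc(-c3ccc(O)cc3O)cc(=O)c2c1O | target

## Step count and least certain steps

Total step count: 9. Longest linear sequence: 9 steps (1 to 14); 5 and 12 enter as purchased fragments.

Step 5 (key step). The most likely failures are acid-induced loss of benzyl groups with re-alkylation of the very nucleophilic phloroglucinol ring, and acidolysis of the enol-ether C–O bond before the acylation has taken place. A further risk is E/Z isomerisation followed by lactonisation of the activated carboxyl onto the 2'-oxygen with loss of its benzyl group. All three stem from the same trifluoroacetic acid that drives the ring closure. Fallback: the flavone core would be built without any carboxyl activation, setting out from 1. Claisen–Schmidt condensation of 1 with purchasable 1-[2,4-bis(benzyloxy)-6-hydroxyphenyl]ethanone (CC(=O)c1c(O)cc(OCc2ccccc2)cc1OCc1ccccc1; KOH, EtOH, rt) should give the chalcone (E)-1-[2,4-bis(benzyloxy)-6-hydroxyphenyl]-3-[2,4-bis(benzyloxy)phenyl]prop-2-en-1-one F1. Oxidative cyclisation of F1 with catalytic I2 in DMSO at 120 °C closes ring C through the O1–C2 bond and returns to the route at 9.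

Step 3. The addition may be slow, because the 2,4-dialkoxyaryl group pushes electron density onto the β-carbon of the ynoate. Forcing it invites attack through a ring carbon of the ambident phenoxide, and reversible addition could erode the (Z) geometry. Fallback: setting out from 4, anti hydroiodination (NaI, AcOH, 70 °C) should give methyl (Z)-3-[2,4-bis(benzyloxy)phenyl]-3-iodoprop-2-enoate F2. Copper-catalysed vinyl C–O coupling of F2 with 5 (CuI, N,N-dimethylglycine, Cs2CO3, dioxane, 90 °C), which retains the alkene geometry, returns to the route at 6.

Step 6. Over-cleavage is the likely problem: once the chelated benzyl ether is gone, excess BCl3 or warming could begin to remove the 7-, 2'- and 4'-benzyl groups. Fallback: setting out from 9, all four benzyl groups would be removed by hydrogenolysis (H2, Pd/C, EtOAc–MeOH) to give 5,7,2',4'-tetrahydroxyflavone F3. The three non-chelated hydroxyls would then be re-benzylated (BnBr 3.1 equiv, K2CO3, acetone, reflux), the hydrogen-bonded C5 hydroxyl being the least reactive, returning to the route at 10.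

Step 7. Loss of site selectivity is the risk: the electrophile could attack C8, which the same three oxygens activate, or C5' of ring B, which lies para and ortho to two benzyloxy groups; a second iodination is also possible. Fallback: the chain would be delivered to C6 by a sigmatropic shift from O5, setting out from 10.
- Pd(PPh3)4-catalysed Tsuji–Trost O-alkylation with methyl 2-methylbut-3-en-2-yl carbonate (COC(=O)OC(C)(C)C=C) in THF should give 7,2',4'-tris(benzyloxy)-5-[(2-methylbut-3-en-2-yl)oxy]flavone F4.
- Aromatic Claisen rearrangement (Eu(fod)3, CHCl3, 60 °C) can only reach the single ortho carbon C6 and should give 7,2',4'-tris(benzyloxy)-5-hydroxy-6-(3-methylbut-2-en-1-yl)flavone F5.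
- Mukaiyama hydration (Co(acac)2, PhSiH3, O2, THF–i-PrOH) places the hydroxyl on the tertiary carbon and gives 7,2',4'-tris(benzyloxy)-5-hydroxy-6-(3-hydroxy-3-methylbutyl)flavone F6.
- Hydrogenolysis of F6 under the conditions of step 9 returns to the route at 14.

Step 8. Under palladium and copper catalysis the C5 hydroxyl could add to the newly formed alkyne (5-endo-dig cycloisomerisation to a furan fused across C5–C6). Oxidative addition at the doubly ortho-substituted, electron-rich iodide may also be slow enough for oxidative dimerisation of 12 to compete. Fallback: setting out from 11, a Heck reaction with 2-methylbut-3-en-2-ol (C=CC(C)(C)O; Pd(OAc)2, P(o-tol)3, Et3N, DMF, 90 °C) should give 7,2',4'-tris(benzyloxy)-5-hydroxy-6-[(E)-3-hydroxy-3-methylbut-1-en-1-yl]flavone F7, in which no alkyne is available for cyclisation. Hydrogenation of F7 under the conditions of step 9 returns to the route at 14.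

## Further compounds

F1 | step 5 | (E)-1-[2,4-bis(benzyloxy)-6-hydroxyphenyl]-3-[2,4-bis(benzyloxy)phenyl]prop-2-en-1-one | O=C(/C=C/c1ccc(OCc2ccccc2)cc1OCc1ccccc1)c1c(O)cc(OCc2ccccc2)cc1OCc1ccccc1
F2 | step 3 | methyl (Z)-3-[2,4-bis(benzyloxy)phenyl]-3-iodoprop-2-enoate | COC(=O)/C=C(\I)c1ccc(OCc2ccccc2)cc1OCc1ccccc1
F3 | step 6 | 5,7,2',4'-tetrahydroxyflavone | O=c1cc(-c2ccc(O)cc2O)oc2cc(O)cc(O)c12
F4 | step 7 | 7,2',4'-tris(benzyloxy)-5-[(2-methylbut-3-en-2-yl)oxy]flavone | C=CC(C)(C)Oc1cc(OCc2ccccc2)cc2oc(-c3ccc(OCc4ccccc4)cc3OCc3ccccc3)cc(=O)c12
F5 | step 7 | 7,2',4'-tris(benzyloxy)-5-hydroxy-6-(3-methylbut-2-en-1-yl)flavone | CC(C)=CCc1c(OCc2ccccc2)cc2oc(-c3ccc(OCc4ccccc4)cc3OCc3ccccc3)cc(=O)c2c1O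
F6 | step 7 | 7,2',4'-tris(benzyloxy)-5-hydroxy-6-(3-hydroxy-3-methylbutyl)flavone | CC(C)(O)CCc1c(OCc2ccccc2)cc2oc(-c3ccc(OCc4ccccc4)cc3OCc3ccccc3)cc(=O)c2c1O
F7 | step 8 | 7,2',4'-tris(benzyloxy)-5-hydroxy-6-[(E)-3-hydroxy-3-methylbut-1-en-1-yl]flavone | CC(C)(O)/C=C/c1c(OCc2ccccc2)cc2oc(-c3ccc(OCc4ccccc4)cc3OCc3ccccc3)cc(=O)c2c1O
A1 | alternative 1 | 2',4'-bis(benzyloxy)-5,7-dihydroxy-6-[3-methyl-3-(triethylsilyloxy)butyl]flavone | CC(C)(O[Si](CC)(CC)CC)CCc1c(O)cc2oc(-c3ccc(OCc4ccccc4)cc3OCc3ccccc3)cc(=O)c2c1O
A2 | alternative 1 | methyl 2-[3-methyl-3-(triethylsilyloxy)butyl]-3-oxo-4-{6-[2,4-bis(benzyloxy)phenyl]-4-oxo-4H-pyran-2-yl}butanoate (racemic) | COC(=O)C(CCC(C)(C)O[Si](CC)(CC)CC)C(=O)Cc1cc(=O)cc(-c2ccc(OCc3ccccc3)cc2OCc2ccccc2)o1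
A3 | alternative 2 | 5,7,2'-tris(benzyloxy)-4'-hydroxyflavone | O=c1cc(-c2ccc(O)cc2OCc2ccccc2)oc2cc(OCc3ccccc3)cc(OCc3ccccc3)c12
A4 | alternative 2 | 5,7-bis(benzyloxy)-2-ethynyl-4H-chromen-4-one | C#Cc1cc(=O)c2c(OCc3ccccc3)cc(OCc3ccccc3)cc2o1
A5 | alternative 2 | 1-benzyloxy-1,3-bis(trimethylsilyloxy)buta-1,3-diene | C=C(O[Si](C)(C)C)C=C(OCc1ccccc1)O[Si](C)(C)C
A6 | alternative 3 | 2',4'-bis(benzyloxy)-5-hydroxy-6-[3-methyl-3-(triethylsilyloxy)butyl]-7-(triisopropylsilyloxy)flavone | CC(C)(O[Si](CC)(CC)CC)CCc1c(O[Si](C(C)C)(C(C)C)C(C)C)cc2oc(-c3ccc(OCc4ccccc4)cc3OCc3ccccc3)cc(=O)c2c1O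
A7 | alternative 3 | 2-diazo-1-{6-[2,4-bis(benzyloxy)phenyl]-4-oxo-4H-pyran-2-yl}ethan-1-one | [N-]=[N+]=CC(=O)c1cc(=O)cc(-c2ccc(OCc3ccccc3)cc2OCc2ccccc2)o1
A8 | alternative 3 | triethyl{[2-methyl-6-(triisopropylsilyloxy)hex-5-yn-2-yl]oxy}silane | CC(C)(O[Si](CC)(CC)CC)CCC#CO[Si](C(C)C)(C(C)C)C(C)C
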